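The readings stem from a simulated flask from invented constants.

In the maple flask, starting material disappears faster than product appears: at 1.00 h the readings show 16.0 % of it gone and 4 % as product, an induction period.

| flask | starting material | reagent | capture agent | free catalyst | remark |
|---|---|---|---|---|---|
| maple | 0.20 M | 0.24 M | 0.010 M | 1.9 mM | the very flask that is asked about, followed so far |
| flask | 0.20 M | 0.240 M | 0.0100 M | 1.9 mM |  |

maple run (percent of the starting material charged)

| time / h | product / % | starting material / % |
|---|---|---|
| 0.333 | 3 | 95 |
| 0.667 | 3 | 89 |
| 1.00 | 4 | 84 |
| 2.00 | 12 | 80 |
| 4.00 | 28 | 58 |

(scatter of a reading: 2 percentage points)

* apparent order in free catalyst when 5.0 % of the starting material are converted (percent change of the rate of making product for one percent more free catalyst charged)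
* apparent order in reagent when 5.0 % of the starting material are converted (percent change of the rate of making product for one percent more reagent charged)

- the numbers in the tables scatter with a standard deviation of 2 percentage points
- no earlier run changes the charge of free catalyst; that part of a forecast is a guess
- no earlier run changes the charge of reagent; that part of a forecast is a guess

Averaged over the readings at 1.00 h, 2.00 h and 4.00 h, the hold-up, meaning starting material gone but not yet seen as product, is 11.3 %. The charges seem to forbid this. Follow one held molecule: on catalyst or on capture agent it occupies one partner, so the binding ceiling, the summed charges of both over the charge of starting material, is 5.95 %. The hold-up stands above that ceiling by 5.3 percentage points, with a scatter of 2 points on each reading. So the readings point to an intermediate free in solution for the surplus. This reckoning gives no order, since no earlier run varies free catalyst or reagent, and it commits to no number for either.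

The forecast puts the order in free catalyst at 0.6 and in reagent at 0.7: “The reagent's role is untested, so this is largely a guess.”

The flask gives 0.89 in free catalyst and 0.42 in reagent, on this scheme:

    starting material + free catalyst → free catalyst + open intermediate (k = 130 /M/h)
    free catalyst + open intermediate ⇌ catalyst intermediate (K = 360 /M, k = 1100 /M/h)
    reagent + catalyst intermediate → free catalyst + product (k = 79.0 /M/h)
    open intermediate + capture agent → trapped intermediate (k = 1.40 /M/h)

At 1.00 h the catalyst of this flask is split between 52.9 % free catalyst and 47.1 % catalyst intermediate. At 5.00 h open intermediate stands at 8.57 % of the starting material charged, above the ceiling of 5.95 %, while trapped intermediate and catalyst intermediate together hold 1.09 % of that charge.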